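## Retrosynthetic overview

1. The butenolide is attached last: the C12–C13 bond comes from a B‑alkyl Suzuki coupling of 4‑bromofuran‑2(5H)‑one with the 9‑BBN adduct of a C9‑vinyl diene, itself made from the C8=C9 enol triflate.
2. The 2α‑OH, 5α‑H and 6α‑OH come from α‑face hydroboration of a Δ2,Δ5‑diene (labdane numbering).
3. Ring B is made by one‑carbon ring expansion (diazoethane insertion with 1,2‑shift) of a hydrindenone cyclopentanone; this brings in C8 with its methyl and leaves the C9 ketone for triflation.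
4. Ring A with the quaternary C4 and C10 comes from a new desymmetrising dienamine α‑aldol of an enal tethered to 2‑methylcyclopentane‑1,3‑dione, followed by dehydration.
5. The enal comes from Michael addition to acrolein and a Wittig reaction. Ring order: cyclopentane (bought) → ring A → ring B (by expansion) → butenolide.

Assumption: the phosphorus ylide, diazoethane (pre‑distilled ethereal solution from N‑ethyl‑N‑nitrosourea), boranes and the silyl chloride are treated as reagents; in step 3 whichever catalyst antipode delivers the drawn enantiomer is taken.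

## Route

Step 1
Reactants: 1 2‑methylcyclopentane‑1,3‑dione; 2 acrolein (prop‑2‑enal)
Product: 3 3‑(1‑methyl‑2,5‑dioxocyclopentyl)propanal
Conditions: H2O, 23 °C, 24 h
Reagents that add atoms: none
Why: Michael addition of the acidic cyclic 1,3‑dione (as its enol) to acrolein in water gives the C‑alkylated adduct cleanly; the new quaternary carbon is still prochiral, so no stereocentre is formed.

Step 2
Reactants: 3 3‑(1‑methyl‑2,5‑dioxocyclopentyl)propanal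
Product: 4 (2E)‑2‑methyl‑5‑(1‑methyl‑2,5‑dioxocyclopentyl)pent‑2‑enal
Conditions: Ph3P=C(CH3)CHO (1.1 equiv), toluene, 80 °C
Reagents that add atoms: 2‑(triphenylphosphoranylidene)propanal, CC(C=O)=P(c1ccccc1)(c1ccccc1)c1ccccc1
Why: Wittig olefination with the stabilised formyl ylide reacts only at the aldehyde (the ring ketones are inert) and gives the (E)‑2‑methyl enal.

Step 3
Reactants: 4 (2E)‑2‑methyl‑5‑(1‑methyl‑2,5‑dioxocyclopentyl)pent‑2‑enal
Product: 6 (3aS,4R,7aS)‑3a‑hydroxy‑4‑(hydroxymethyl)‑4,7a‑dimethyl‑2,3,3a,4,7,7a‑hexahydro‑1H‑inden‑1‑one, via aldol aldehyde 5 (not isolated)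
Conditions: 1‑(trans‑2‑aminocyclohexyl)‑3‑[3,5‑bis(trifluoromethyl)phenyl]thiourea (20 mol %; enantiomer as required for 5), 4‑nitrobenzoic acid (20 mol %), toluene, 30 °C; then MeOH, NaBH4 (0.5 equiv), −60 °C
Reagents that add atoms: none
Why: Proposed new method: the primary amine condenses with the α‑branched enal and reversible γ‑deprotonation gives a dienamine whose α‑carbon (the only site that can close a six‑membered ring) adds to one of the two enantiotopic ring carbonyls held by the thiourea, so that ring A, the quaternary C‑4 (formyl gauche to the H‑bonded carbonyl oxygen, hence cis to the new OH and to the angular methyl), C‑3a and the quaternary C‑7a are set in one desymmetrising aldol while the C5=C6 alkene is kept, and borohydride then traps the retro‑aldol‑prone aldehyde in the same flask; the closest known reactions are the Hajos–Parrish–Eder–Sauer–Wiechert aldol, 6‑enolexo aldolisations of aldehyde enamines and primary‑amine dienamine catalysis of α‑branched enals.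

Step 4
Reactants: 6 (3aS,4R,7aS)‑3a‑hydroxy‑4‑(hydroxymethyl)‑4,7a‑dimethyl‑2,3,3a,4,7,7a‑hexahydro‑1H‑inden‑1‑one
Product: 7 (3aS,4R,7aS)‑3a‑hydroxy‑4,7a‑dimethyl‑4‑[(triethylsilyloxy)methyl]‑2,3,3a,4,7,7a‑hexahydro‑1H‑inden‑1‑one
Conditions: TESCl (1.1 equiv), imidazole, CH2Cl2, −20 °C
Reagents that add atoms: chlorotriethylsilane, CC[Si](Cl)(CC)CC
Why: Silyl ether formation is selective for the primary alcohol over the very hindered tertiary alcohol.

Step 5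
Reactants: 7 (3aS,4R,7aS)‑3a‑hydroxy‑4,7a‑dimethyl‑4‑[(triethylsilyloxy)methyl]‑2,3,3a,4,7,7a‑hexahydro‑1H‑inden‑1‑one
Product: 8 (4S,7aS)‑4,7a‑dimethyl‑4‑[(triethylsilyloxy)methyl]‑2,4,7,7a‑tetrahydro‑1H‑inden‑1‑one
Conditions: Burgess reagent (2 equiv), benzene, 50 °C
Reagents that add atoms: none
Why: Burgess syn‑elimination of the tertiary alcohol can only go towards C‑3 because both other neighbours are quaternary, and its concerted course avoids a free cation that could undergo Wagner–Meerwein shifts; the carbinol stereocentre is erased.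

Step 6
Reactants: 8 (4S,7aS)‑4,7a‑dimethyl‑4‑[(triethylsilyloxy)methyl]‑2,4,7,7a‑tetrahydro‑1H‑inden‑1‑one
Product: 9 (5S,8aS)‑2,5,8a‑trimethyl‑5‑[(triethylsilyloxy)methyl]‑3,5,8,8a‑tetrahydronaphthalen‑1(2H)‑one (C‑2 epimers)
Conditions: CH3CHN2 (1.5 equiv, Et2O), Sc(OTf)3 (10 mol %), toluene, −78 → −40 °C
Reagents that add atoms: diazoethane, CC=[N+]=[N-]
Why: Lewis‑acid‑catalysed diazoalkane–ketone homologation (Tiffeneau–Demjanov‑type 1,2‑shift): diazoethane adds to the Sc‑activated cyclopentanone and the allylic CH2, not the quaternary carbon, migrates with loss of N2 (as in D‑homoannulation of 17‑oxo steroids), so the five‑membered ring becomes ring B with the C‑8 methyl in place; the new CH(CH3) centre forms as a mixture that is erased in step 7.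

Step 7
Reactants: 9 (5S,8aS)‑2,5,8a‑trimethyl‑5‑[(triethylsilyloxy)methyl]‑3,5,8,8a‑tetrahydronaphthalen‑1(2H)‑one
Product: 10 (5S,8aS)‑2,5,8a‑trimethyl‑5‑[(triethylsilyloxy)methyl]‑3,5,8,8a‑tetrahydronaphthalen‑1‑yl trifluoromethanesulfonate
Conditions: KHMDS, THF, −78 °C; Comins' reagent, −78 → 0 °C
Reagents that add atoms: N‑(5‑chloropyridin‑2‑yl)bis(trifluoromethanesulfonimide), FC(F)(F)S(=O)(=O)N(c1ccc(Cl)cn1)S(=O)(=O)C(F)(F)F
Why: The ketone can enolise only towards C‑2 (the other α‑carbon is quaternary), so deprotonation and O‑triflation give the tetrasubstituted enol triflate regiospecifically.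

Step 8
Reactants: 10 (5S,8aS)‑2,5,8a‑trimethyl‑5‑[(triethylsilyloxy)methyl]‑3,5,8,8a‑tetrahydronaphthalen‑1‑yl trifluoromethanesulfonate
Product: 14 (4S,4aS,5S,7S,8aS)‑4,7‑dihydroxy‑5‑(hydroxymethyl)‑2,5,8a‑trimethyl‑3,4,4a,5,6,7,8,8a‑octahydronaphthalen‑1‑yl trifluoromethanesulfonate, via C7 borane 11 (not isolated), via bisborane 12 (not isolated), via silyl diol 13 (not isolated)
Conditions: 9‑BBN (1.5 equiv), THF, 60 °C; BH3·THF (3 equiv), 0 → 23 °C; H2O2, aq. NaHCO3, 0 °C; then 1 M HCl, 23 °C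
Reagents that add atoms: 9‑borabicyclo[3.3.1]nonane, B1C2CCCC1CCC2 (boron only in 11 and 12); borane–THF, B (boron only in 12); hydrogen peroxide, OO (the two new oxygen atoms)
Why: Hydroboration–oxidation: 9‑BBN adds to the cis‑disubstituted ring‑A alkene with boron on the carbon remote from the quaternary centre and BH3 then adds to the hindered trisubstituted alkene, both syn from the α‑face opposite the angular methyl and the CH2OSiEt3 group (as with Δ5‑steroids), which after oxidation with retention sets the equatorial 2α‑OH, the 5α‑H (trans ring fusion) and the 6α‑OH; the electron‑poor tetrasubstituted enol triflate is inert, and acid then cleaves the silyl ether in the same pot.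

Step 9
Reactants: 14 (4S,4aS,5S,7S,8aS)‑4,7‑dihydroxy‑5‑(hydroxymethyl)‑2,5,8a‑trimethyl‑3,4,4a,5,6,7,8,8a‑octahydronaphthalen‑1‑yl trifluoromethanesulfonate; 15 potassium ethenyltrifluoroborate
Product: 16 (4S,4aR,5S,7R,8aS)‑1‑ethenyl‑5‑(hydroxymethyl)‑2,5,8a‑trimethyl‑3,4,4a,5,6,7,8,8a‑octahydronaphthalene‑4,7‑diol
Conditions: PdCl2(dppf)·CH2Cl2 (5 mol %), Cs2CO3, THF/H2O 9:1, 70 °C
Reagents that add atoms: none
Why: Suzuki–Miyaura coupling of the alkenyl triflate with the vinyltrifluoroborate installs C‑11/C‑12 as a 1,3‑diene; free hydroxyls are tolerated and no stereocentre is touched.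

Step 10
Reactants: 16 (4S,4aR,5S,7R,8aS)‑1‑ethenyl‑5‑(hydroxymethyl)‑2,5,8a‑trimethyl‑3,4,4a,5,6,7,8,8a‑octahydronaphthalene‑4,7‑diol; 17 4‑bromofuran‑2(5H)‑one
Product: 19 4‑{2‑[(4S,4aR,5S,7R,8aS)‑4,7‑dihydroxy‑5‑(hydroxymethyl)‑2,5,8a‑trimethyl‑3,4,4a,5,6,7,8,8a‑octahydronaphthalen‑1‑yl]ethyl}furan‑2(5H)‑one, via alkylborane 18 (not isolated)
Conditions: 9‑BBN (5 equiv), THF, 0 → 23 °C; then aq. K3PO4, 17, PdCl2(dppf) (5 mol %), AsPh3 (10 mol %), DMF, 40 °C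
Reagents that add atoms: 9‑borabicyclo[3.3.1]nonane, B1C2CCCC1CCC2 (boron only in 18)
Why: 9‑BBN hydroborates only the terminal vinyl group (anti‑Markovnikov; the tetrasubstituted alkene is inert, the hydroxyls are O‑borylated transiently), and the primary B‑alkyl‑9‑BBN undergoes B‑alkyl Suzuki–Miyaura coupling with the β‑bromobutenolide under mild phosphate base, forming C12–C13 without touching any stereocentre.

## Compound list

1 | 2‑methylcyclopentane‑1,3‑dione | CC1C(=O)CCC1=O | starting material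
2 | acrolein (prop‑2‑enal) | C=CC=O | starting material
3 | 3‑(1‑methyl‑2,5‑dioxocyclopentyl)propanal | CC1(CCC=O)C(=O)CCC1=O | intermediate
4 | (2E)‑2‑methyl‑5‑(1‑methyl‑2,5‑dioxocyclopentyl)pent‑2‑enal | CC1(CC/C=C(\C)C=O)C(=O)CCC1=O | intermediate
5 | (3aS,4S,7aS)‑3a‑hydroxy‑4,7a‑dimethyl‑1‑oxo‑2,3,3a,4,7,7a‑hexahydro‑1H‑indene‑4‑carbaldehyde (OH, CHO and 7a‑CH3 all cis) | O=C[C@@]1(C)C=CC[C@]2(C)C(=O)CC[C@]12O | intermediate (not isolated)
6 | (3aS,4R,7aS)‑3a‑hydroxy‑4‑(hydroxymethyl)‑4,7a‑dimethyl‑2,3,3a,4,7,7a‑hexahydro‑1H‑inden‑1‑one | OC[C@@]1(C)C=CC[C@]2(C)C(=O)CC[C@]12O | intermediate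
7 | (3aS,4R,7aS)‑3a‑hydroxy‑4,7a‑dimethyl‑4‑[(triethylsilyloxy)methyl]‑2,3,3a,4,7,7a‑hexahydro‑1H‑inden‑1‑one | CC[Si](CC)(CC)OC[C@@]1(C)C=CC[C@]2(C)C(=O)CC[C@]12O | intermediate
8 | (4S,7aS)‑4,7a‑dimethyl‑4‑[(triethylsilyloxy)methyl]‑2,4,7,7a‑tetrahydro‑1H‑inden‑1‑one | CC[Si](CC)(CC)OC[C@@]1(C)C=CC[C@]2(C)C(=O)CC=C12 | intermediate
9 | (5S,8aS)‑2,5,8a‑trimethyl‑5‑[(triethylsilyloxy)methyl]‑3,5,8,8a‑tetrahydronaphthalen‑1(2H)‑one (C‑2 epimers) | CC[Si](CC)(CC)OC[C@@]1(C)C=CC[C@]2(C)C(=O)C(C)CC=C12 | intermediate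
10 | (5S,8aS)‑2,5,8a‑trimethyl‑5‑[(triethylsilyloxy)methyl]‑3,5,8,8a‑tetrahydronaphthalen‑1‑yl trifluoromethanesulfonate | CC[Si](CC)(CC)OC[C@@]1(C)C=CC[C@]2(C)C(OS(=O)(=O)C(F)(F)F)=C(C)CC=C12 | intermediate
11 | (5S,7S,8aS)‑7‑(9‑borabicyclo[3.3.1]nonan‑9‑yl)‑2,5,8a‑trimethyl‑5‑[(triethylsilyloxy)methyl]‑3,5,6,7,8,8a‑hexahydronaphthalen‑1‑yl trifluoromethanesulfonate (boron trans to the 8a‑methyl) | CC[Si](CC)(CC)OC[C@@]1(C)C[C@H](B2C3CCCC2CCC3)C[C@]2(C)C(OS(=O)(=O)C(F)(F)F)=C(C)CC=C12 | intermediate (not isolated)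
12 | (4S,4aS,5S,7S,8aS)‑4‑boranyl‑7‑(9‑borabicyclo[3.3.1]nonan‑9‑yl)‑2,5,8a‑trimethyl‑5‑[(triethylsilyloxy)methyl]‑3,4,4a,5,6,7,8,8a‑octahydronaphthalen‑1‑yl trifluoromethanesulfonate | CC[Si](CC)(CC)OC[C@@]1(C)C[C@H](B2C3CCCC2CCC3)C[C@]2(C)C(OS(=O)(=O)C(F)(F)F)=C(C)C[C@H](B)[C@@H]12 | intermediate (not isolated)
13 | (4S,4aS,5S,7S,8aS)‑4,7‑dihydroxy‑2,5,8a‑trimethyl‑5‑[(triethylsilyloxy)methyl]‑3,4,4a,5,6,7,8,8a‑octahydronaphthalen‑1‑yl trifluoromethanesulfonate | CC[Si](CC)(CC)OC[C@@]1(C)C[C@H](O)C[C@]2(C)C(OS(=O)(=O)C(F)(F)F)=C(C)C[C@H](O)[C@@H]12 | intermediate (not isolated)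
14 | (4S,4aS,5S,7S,8aS)‑4,7‑dihydroxy‑5‑(hydroxymethyl)‑2,5,8a‑trimethyl‑3,4,4a,5,6,7,8,8a‑octahydronaphthalen‑1‑yl trifluoromethanesulfonate | OC[C@@]1(C)C[C@H](O)C[C@]2(C)C(OS(=O)(=O)C(F)(F)F)=C(C)C[C@H](O)[C@@H]12 | intermediate
15 | potassium ethenyltrifluoroborate | C=C[B-](F)(F)F.[K+] | starting material
16 | (4S,4aR,5S,7R,8aS)‑1‑ethenyl‑5‑(hydroxymethyl)‑2,5,8a‑trimethyl‑3,4,4a,5,6,7,8,8a‑octahydronaphthalene‑4,7‑diol | OC[C@@]1(C)C[C@H](O)C[C@]2(C)C(C=C)=C(C)C[C@H](O)[C@@H]12 | intermediate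
17 | 4‑bromofuran‑2(5H)‑one | O=C1C=C(Br)CO1 | starting material
18 | (4S,4aR,5S,7R,8aS)‑1‑[2‑(9‑borabicyclo[3.3.1]nonan‑9‑yl)ethyl]‑5‑(hydroxymethyl)‑2,5,8a‑trimethyl‑3,4,4a,5,6,7,8,8a‑octahydronaphthalene‑4,7‑diol (hydroxyls drawn free) | OC[C@@]1(C)C[C@H](O)C[C@]2(C)C(CCB3C4CCCC3CCC4)=C(C)C[C@H](O)[C@@H]12 | intermediate (not isolated)
19 | 4‑{2‑[(4S,4aR,5S,7R,8aS)‑4,7‑dihydroxy‑5‑(hydroxymethyl)‑2,5,8a‑trimethyl‑3,4,4a,5,6,7,8,8a‑octahydronaphthalen‑1‑yl]ethyl}furan‑2(5H)‑one (CNP0387838.1) | CC1=C(CCC2=CC(=O)OC2)[C@@]2(C)C[C@@H](O)C[C@](C)(CO)[C@@H]2[C@@H](O)C1 | target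

## Step count and risks

Total steps: 10. Longest linear sequence: 10 (from 1).

**Step 3 (the new desymmetrising dienamine α‑aldol).** The ring closure is strained (four coplanar ring atoms), the ketol has three contiguous fully substituted carbons and may sit on the retro‑aldol side, and the catalyst's sense of induction is unproven. The fallback sets out from 3 and comes back at 7, making the same C4–C5 bond with known metal‑enolate chemistry.
- Aldehyde 3 is α‑brominated (NBS, cat. DL‑proline, CH2Cl2, 0 °C) to 2‑bromo‑3‑(1‑methyl‑2,5‑dioxocyclopentyl)propanal F1.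
- Without isolation, Wittig reaction with methyl 2‑(triphenylphosphoranylidene)propanoate gives methyl (2E)‑4‑bromo‑2‑methyl‑5‑(1‑methyl‑2,5‑dioxocyclopentyl)pent‑2‑enoate F2.
- Corey–Bakshi–Shibata reduction (Me‑CBS, BH3·SMe2, −40 °C; catalyst antipode chosen for the (1R,2R) alcohol) desymmetrises the dione to methyl (2E)‑4‑bromo‑5‑[(1R,2R)‑2‑hydroxy‑1‑methyl‑5‑oxocyclopentyl]‑2‑methylpent‑2‑enoate F3.
- A vinylogous chromium‑Reformatsky cyclisation (CrCl2, cat. LiI, THF) closes ring A to methyl (1R,3aR,4S,7aR)‑1,3a‑dihydroxy‑4,7a‑dimethyl‑2,3,3a,4,7,7a‑hexahydro‑1H‑indene‑4‑carboxylate F4. α‑Attack is enforced by ring size and the chelated transition state puts the ester cis to the new hydroxyl.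
- LiAlH4 reduces the ester to (1R,3aS,4R,7aR)‑4‑(hydroxymethyl)‑4,7a‑dimethyl‑2,3,3a,4,7,7a‑hexahydro‑1H‑indene‑1,3a‑diol F5.
- TESCl/imidazole silylates the primary alcohol to (1R,3aS,4R,7aR)‑4,7a‑dimethyl‑4‑[(triethylsilyloxy)methyl]‑2,3,3a,4,7,7a‑hexahydro‑1H‑indene‑1,3a‑diol F6.
- Dess–Martin oxidation of the secondary alcohol gives 7.

**Step 6 (ring expansion).** Diazoethane may add sluggishly to the hindered ketone, insert twice, or show imperfect migration selectivity. The fallback sets out from 8 and comes back at 9; it brings in the methyl by enolate alkylation instead of with the diazoalkane.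
- TMSCHN2, BF3·OEt2, CH2Cl2, −78 °C gives (5S,8aS)‑5,8a‑dimethyl‑5‑[(triethylsilyloxy)methyl]‑2‑(trimethylsilyl)‑3,5,8,8a‑tetrahydronaphthalen‑1(2H)‑one F7.
- Protodesilylation (K2CO3, MeOH) gives (5S,8aS)‑5,8a‑dimethyl‑5‑[(triethylsilyloxy)methyl]‑3,5,8,8a‑tetrahydronaphthalen‑1(2H)‑one F8.
- LDA, THF, −78 °C, then MeI, methylates the only enolisable position and gives 9.

**Step 10 (B‑alkyl Suzuki coupling with the base‑sensitive bromobutenolide).** The bromobutenolide may decompose under the aqueous base, or the hindered triol borane may couple poorly. The fallback sets out from 16 and comes back at 19; it builds the butenolide by furan oxidation instead of coupling it intact.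
- Borane 18 is coupled with 3‑bromofuran (Brc1ccoc1; PdCl2(dppf), K3PO4, DMF/H2O) to (4S,4aR,5S,7R,8aS)‑1‑[2‑(furan‑3‑yl)ethyl]‑5‑(hydroxymethyl)‑2,5,8a‑trimethyl‑3,4,4a,5,6,7,8,8a‑octahydronaphthalene‑4,7‑diol F9.
- Photo‑oxygenation with a hindered base (O2, rose bengal, hν, iPr2NEt, CH2Cl2, −78 °C) gives regioselectively 4‑{2‑[(4S,4aR,5S,7R,8aS)‑4,7‑dihydroxy‑5‑(hydroxymethyl)‑2,5,8a‑trimethyl‑3,4,4a,5,6,7,8,8a‑octahydronaphthalen‑1‑yl]ethyl}‑5‑hydroxyfuran‑2(5H)‑one F10. Competing ene reaction of singlet oxygen at the tetrasubstituted alkene is the residual risk here.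
- NaBH4, EtOH, 0 °C, then acidification, gives 19.

## Further compounds

F1 | step 3 | 2‑bromo‑3‑(1‑methyl‑2,5‑dioxocyclopentyl)propanal (racemic) | CC1(CC(Br)C=O)C(=O)CCC1=O
F2 | step 3 | methyl (2E)‑4‑bromo‑2‑methyl‑5‑(1‑methyl‑2,5‑dioxocyclopentyl)pent‑2‑enoate (racemic) | COC(=O)/C(C)=C/C(Br)CC1(C)C(=O)CCC1=O
F3 | step 3 | methyl (2E)‑4‑bromo‑5‑[(1R,2R)‑2‑hydroxy‑1‑methyl‑5‑oxocyclopentyl]‑2‑methylpent‑2‑enoate (C‑4 epimers) | COC(=O)/C(C)=C/C(Br)C[C@]1(C)[C@H](O)CCC1=O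
F4 | step 3 | methyl (1R,3aR,4S,7aR)‑1,3a‑dihydroxy‑4,7a‑dimethyl‑2,3,3a,4,7,7a‑hexahydro‑1H‑indene‑4‑carboxylate | COC(=O)[C@@]1(C)C=CC[C@]2(C)[C@H](O)CC[C@]12O
F5 | step 3 | (1R,3aS,4R,7aR)‑4‑(hydroxymethyl)‑4,7a‑dimethyl‑2,3,3a,4,7,7a‑hexahydro‑1H‑indene‑1,3a‑diol | OC[C@@]1(C)C=CC[C@]2(C)[C@H](O)CC[C@]12O
F6 | step 3 | (1R,3aS,4R,7aR)‑4,7a‑dimethyl‑4‑[(triethylsilyloxy)methyl]‑2,3,3a,4,7,7a‑hexahydro‑1H‑indene‑1,3a‑diol | CC[Si](CC)(CC)OC[C@@]1(C)C=CC[C@]2(C)[C@H](O)CC[C@]12O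
F7 | step 6 | (5S,8aS)‑5,8a‑dimethyl‑5‑[(triethylsilyloxy)methyl]‑2‑(trimethylsilyl)‑3,5,8,8a‑tetrahydronaphthalen‑1(2H)‑one (C‑2 epimers) | CC[Si](CC)(CC)OC[C@@]1(C)C=CC[C@]2(C)C(=O)C([Si](C)(C)C)CC=C12
F8 | step 6 | (5S,8aS)‑5,8a‑dimethyl‑5‑[(triethylsilyloxy)methyl]‑3,5,8,8a‑tetrahydronaphthalen‑1(2H)‑one | CC[Si](CC)(CC)OC[C@@]1(C)C=CC[C@]2(C)C(=O)CCC=C12
F9 | step 10 | (4S,4aR,5S,7R,8aS)‑1‑[2‑(furan‑3‑yl)ethyl]‑5‑(hydroxymethyl)‑2,5,8a‑trimethyl‑3,4,4a,5,6,7,8,8a‑octahydronaphthalene‑4,7‑diol | OC[C@@]1(C)C[C@H](O)C[C@]2(C)C(CCc3ccoc3)=C(C)C[C@H](O)[C@@H]12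
F10 | step 10 | 4‑{2‑[(4S,4aR,5S,7R,8aS)‑4,7‑dihydroxy‑5‑(hydroxymethyl)‑2,5,8a‑trimethyl‑3,4,4a,5,6,7,8,8a‑octahydronaphthalen‑1‑yl]ethyl}‑5‑hydroxyfuran‑2(5H)‑one (hemiacetal epimers) | OC[C@@]1(C)C[C@H](O)C[C@]2(C)C(CCC3=CC(=O)OC3O)=C(C)C[C@H](O)[C@@H]12
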